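**Strategy.** Ring atoms: C1 (CH bearing the side chain), C2–C3 (epoxide), C4=C5 (alkene), C6 (quaternary). The carbocycle is cut at C5–C6, where the vinylic CH meets the carbon carrying methyl and γ-pyrone; this vinyl–quaternary junction of the cyclohexene is the feature exploited. A 6-exo-trig reductive Heck cyclisation of an acyclic (Z,Z)-dienyl iodide onto a 1-(pyronyl)vinyl group closes this bond, sets C6 under control of C1 and turns the exocyclic methylene into the C6 methyl, giving the trimethylcyclohexadiene in one operation. The precursor is an iodotriene whose C1 centre comes from iridium-catalysed allylic alkylation; epoxidation of C2=C3 and a reagent-controlled syn-aldol with pentan-3-one finish the route.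

Key step: step 16

Remark (assumption): the antipodes of the two chiral controllers, the (Sa,S,S)-phosphoramidite in step 13 and (+)-Ipc2BOTf [from (−)-α-pinene] in step 20, are written on the basis of the usual models (attack anti to iridium at the substituted allyl terminus; re-face addition to the aldehyde by analogy with the corresponding allylboranes); the mirror-image controller would be taken if the sense were the opposite.

Step 1
Reactants: 1 methyl 2-methyl-3-oxopentanoate; 2 N-methoxy-N-methylacetamide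
Product: 3 methyl 2,4-dimethyl-3,5-dioxohexanoate
Conditions: LiN(iPr)2 (3 equiv), THF, −78 → 0 °C; then 2, −78 °C → rt; aq. HCl
Reagents that add atoms: none
Why: Claisen-type γ-acylation of the β-keto ester dianion, in which the terminal carbanion is the more nucleophilic site and the Weinreb amide delivers one acetyl group through its stable tetrahedral chelate; the methine centres formed are enolisable and of no stereochemical consequence.

Step 2
Reactants: 3 methyl 2,4-dimethyl-3,5-dioxohexanoate
Product: 4 4-hydroxy-3,5,6-trimethyl-2H-pyran-2-one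
Conditions: DBU, toluene, 80 °C
Reagents that add atoms: none
Why: Base-promoted cyclisation of the triketide (intramolecular O-acylation of the terminal enol by the methyl ester) should give the 4-hydroxy-2-pyranone with loss of methanol.

Step 3
Reactants: 4 4-hydroxy-3,5,6-trimethyl-2H-pyran-2-one
Product: 5 2-methoxy-3,5,6-trimethyl-4H-pyran-4-one
Conditions: MeOTf, CH2Cl2, rt; then aq. NaHCO3
Reagents that add atoms: methyl trifluoromethanesulfonate, COS(=O)(=O)C(F)(F)F
Why: O-Methylation with a hard methylating agent takes place at the lactone carbonyl oxygen, the most basic site of the vinylogous acid, and loss of the hydroxyl proton from the pyrylium intermediate should give the 2-methoxy-4-pyranone.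

Step 4
Reactants: 5 2-methoxy-3,5,6-trimethyl-4H-pyran-4-one
Product: 6 diethyl [(6-methoxy-3,5-dimethyl-4-oxo-4H-pyran-2-yl)methyl]phosphonate
Conditions: LiN(SiMe3)2 (2.2 equiv), THF, −78 °C; ClP(O)(OEt)2, −78 → 0 °C; aq. NH4Cl
Reagents that add atoms: diethyl chlorophosphate, CCOP(=O)(Cl)OCC
Why: The 6-methyl group is the vinylogous α-position of the γ-pyrone and is lithiated selectively, and C-phosphorylation of this extended enolate (phosphonate formation from a stabilised carbanion, the second equivalent of base absorbing the more acidic product) should give the phosphonate.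

Step 5
Reactants: 7 prop-2-yn-1-ol
Product: 9 (Z)-3-iodo-2-methylprop-2-en-1-ol, via vinylmagnesium alkoxide 8 (not isolated)
Conditions: MeMgBr (3 equiv), CuI (10 mol%), THF, −10 °C → rt; then I2, −10 °C; aq. NH4Cl
Reagents that add atoms: methylmagnesium bromide, C[Mg]Br; iodine, II
Why: Copper-catalysed anti-carbomagnesiation of the propargylic alkoxide delivers methyl to the proximal alkyne carbon and gives a five-membered chelate in which C–Mg is cis to the CH2O group, so that iodinolysis with retention fixes the Z iodoalkene.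

Step 6
Reactants: 9 (Z)-3-iodo-2-methylprop-2-en-1-ol
Product: 10 (Z)-3-iodo-2-methylprop-2-enal
Conditions: MnO2, CH2Cl2, rt, dark
Reagents that add atoms: none
Why: Heterogeneous MnO2 oxidation of the allylic alcohol under neutral conditions should keep the Z geometry of the sensitive enal.

Step 7
Reactants: 10 (Z)-3-iodo-2-methylprop-2-enal; 11 methyl 2-[bis(2,2,2-trifluoroethoxy)phosphoryl]propanoate
Product: 12 methyl (2Z,4Z)-5-iodo-2,4-dimethylpenta-2,4-dienoate
Conditions: KN(SiMe3)2, 18-crown-6, THF, −78 °C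
Reagents that add atoms: none
Why: Still–Gennari olefination, in which the bis(trifluoroethyl) phosphonate under dissociating conditions eliminates under kinetic control to the Z trisubstituted enoate and so sets the C2=C3 geometry needed for ring closure.

Step 8
Reactants: 12 methyl (2Z,4Z)-5-iodo-2,4-dimethylpenta-2,4-dienoate
Product: 13 (2Z,4Z)-5-iodo-2,4-dimethylpenta-2,4-dien-1-ol
Conditions: iBu2AlH (2.2 equiv), CH2Cl2, −78 °C; aq. Rochelle salt
Reagents that add atoms: none
Why: 1,2-Reduction of the conjugated ester with iBu2AlH at low temperature should give the allylic alcohol without touching the iodoalkene or the alkene geometry.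

Step 9
Reactants: 13 (2Z,4Z)-5-iodo-2,4-dimethylpenta-2,4-dien-1-ol
Product: 14 (2Z,4Z)-5-iodo-2,4-dimethylpenta-2,4-dienal
Conditions: MnO2, CH2Cl2, rt, dark
Reagents that add atoms: none
Why: Allylic oxidation on MnO2 under neutral conditions, as in step 6, should preserve both Z alkenes.

Step 10
Reactants: 14 (2Z,4Z)-5-iodo-2,4-dimethylpenta-2,4-dienal; 15 triethyl phosphonoacetate
Product: 16 ethyl (2E,4Z,6Z)-7-iodo-4,6-dimethylhepta-2,4,6-trienoate
Conditions: NaH, THF, 0 °C → rt
Reagents that add atoms: none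
Why: Horner–Wadsworth–Emmons olefination with the stabilised phosphonate anion should give the E enoate.

Step 11
Reactants: 16 ethyl (2E,4Z,6Z)-7-iodo-4,6-dimethylhepta-2,4,6-trienoate
Product: 17 (2E,4Z,6Z)-7-iodo-4,6-dimethylhepta-2,4,6-trien-1-ol
Conditions: iBu2AlH (2.2 equiv), CH2Cl2, −78 °C; aq. Rochelle salt
Reagents that add atoms: none
Why: 1,2-Reduction of the enoate with iBu2AlH, as in step 8, should give the primary allylic alcohol.

Step 12
Reactants: 17 (2E,4Z,6Z)-7-iodo-4,6-dimethylhepta-2,4,6-trien-1-ol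
Product: 18 (2E,4Z,6Z)-7-iodo-4,6-dimethylhepta-2,4,6-trien-1-yl methyl carbonate
Conditions: ClCO2Me, pyridine, CH2Cl2, 0 °C
Reagents that add atoms: methyl chloroformate, COC(=O)Cl
Why: Acylation of the allylic alcohol with the chloroformate gives the carbonate, whose ionisation later releases methoxide as the internal base.

Step 13
Reactants: 6 diethyl [(6-methoxy-3,5-dimethyl-4-oxo-4H-pyran-2-yl)methyl]phosphonate; 18 (2E,4Z,6Z)-7-iodo-4,6-dimethylhepta-2,4,6-trien-1-yl methyl carbonate
Product: 19 diethyl [(2S,3Z,5Z)-2-ethenyl-6-iodo-1-(6-methoxy-3,5-dimethyl-4-oxo-4H-pyran-2-yl)-3,5-dimethylhexa-3,5-dien-1-yl]phosphonate (both epimers at C-1)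
Conditions: [Ir(cod)Cl]2 (2 mol%), (Sa,S,S)-O,O'-(1,1'-binaphthyl-2,2'-diyl) N,N-bis(1-phenylethyl)phosphoramidite (4 mol%), TBD (8 mol%), THF, rt → 40 °C
Reagents that add atoms: none
Why: Iridium-catalysed asymmetric allylic alkylation, in which the cyclometallated iridium–phosphoramidite complex ionises the carbonate, the liberated methoxide deprotonates the phosphonate, and the stabilised carbanion attacks the substituted allyl terminus anti to the metal, so that the ligand sets the allylic stereocentre (C1 of the later ring) while the centre next to phosphorus is removed in the next step.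

Step 14
Reactants: 19 diethyl [(2S,3Z,5Z)-2-ethenyl-6-iodo-1-(6-methoxy-3,5-dimethyl-4-oxo-4H-pyran-2-yl)-3,5-dimethylhexa-3,5-dien-1-yl]phosphonate
Product: 20 2-[(3S,4Z,6Z)-3-ethenyl-7-iodo-4,6-dimethylhepta-1,4,6-trien-2-yl]-6-methoxy-3,5-dimethyl-4H-pyran-4-one
Conditions: NaH (1.05 equiv), THF, 0 °C; (CH2O)n, 0 °C → rt
Reagents that add atoms: formaldehyde (as paraformaldehyde), C=O
Why: Horner–Wadsworth–Emmons methylenation with formaldehyde converts the phosphonate carbon into the 1,1-disubstituted alkene conjugated with the pyrone and removes the inconsequential stereocentre.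

Step 15
Reactants: 20 2-[(3S,4Z,6Z)-3-ethenyl-7-iodo-4,6-dimethylhepta-1,4,6-trien-2-yl]-6-methoxy-3,5-dimethyl-4H-pyran-4-one
Product: 22 2-[(3S,4Z,6Z)-3-(2-hydroxyethyl)-7-iodo-4,6-dimethylhepta-1,4,6-trien-2-yl]-6-methoxy-3,5-dimethyl-4H-pyran-4-one, via B-alkyl-9-BBN adduct 21 (not isolated)
Conditions: 9-BBN-H (1.3 equiv), THF, 0 °C → rt; then aq. NaOAc, 30% H2O2, 0 °C → rt
Reagents that add atoms: hydrogen peroxide, OO
Why: Hydroboration–oxidation, in which 9-BBN-H should add anti-Markovnikov to the monosubstituted vinyl group much faster than to the hindered, electron-poor pyronyl alkene, the trisubstituted diene or the iodoalkene, and buffered peroxide oxidises the C–B bond with retention.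

Step 16
Reactants: 22 2-[(3S,4Z,6Z)-3-(2-hydroxyethyl)-7-iodo-4,6-dimethylhepta-1,4,6-trien-2-yl]-6-methoxy-3,5-dimethyl-4H-pyran-4-one
Product: 25 2-[(1R,6S)-6-(2-hydroxyethyl)-1,3,5-trimethylcyclohexa-2,4-dien-1-yl]-6-methoxy-3,5-dimethyl-4H-pyran-4-one, via alkenylpalladium iodide 23 (not isolated), via alkylpalladium iodide 24 (not isolated)
Conditions: Pd(OAc)2 (10 mol%), PPh3 (25 mol%), HCO2Na (1.5 equiv), Et4NCl (1 equiv), DMF, 70 °C
Reagents that add atoms: none
Why: Zerovalent palladium inserts into the C–I bond with retention of the Z geometry, the alkenylpalladium iodide 23 adds syn across the 1-(pyronyl)vinyl group so that C5 bonds to the internal carbon C6, and the neopentyl-type alkylpalladium 24, which has no β-hydrogen, is intercepted by formate (decarboxylation to a palladium hydride, then C–H reductive elimination) to give the C6 methyl group. The closest known reaction type is the intramolecular reductive Heck cyclisation (carbopalladation followed by hydride capture) used to build all-carbon quaternary centres. The six-membered carbocycle is closed in the 6-exo-trig mode, 7-endo closure being disfavoured by the tether length and by the 1,1-disubstitution of the acceptor alkene. The new stereocentre C6 is controlled by C1: allylic 1,2-strain with the C2 methyl group places the hydroxyethyl chain pseudoaxial, and the alkene should insert with its CH2–Pd terminus and the palladium ligands on the opposite ring face, so that the new methyl ends trans and the pyrone cis to the side chain. The step needs exo regioselectivity, hydride capture faster than 3-exo attack of 24 on the C4=C5 bond, and no reduction of 23 before cyclisation; the short tether, the absence of β-hydrogens in 24, the excess of formate and the speed of the intramolecular insertion should secure this, and 22 holds no other alkene within reach of C5.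

Step 17
Reactants: 25 2-[(1R,6S)-6-(2-hydroxyethyl)-1,3,5-trimethylcyclohexa-2,4-dien-1-yl]-6-methoxy-3,5-dimethyl-4H-pyran-4-one
Product: 26 2-[(1S,6R)-6-(6-methoxy-3,5-dimethyl-4-oxo-4H-pyran-2-yl)-2,4,6-trimethylcyclohexa-2,4-dien-1-yl]acetaldehyde
Conditions: Dess–Martin periodinane, NaHCO3, CH2Cl2, 0 °C → rt
Reagents that add atoms: none
Why: Dess–Martin oxidation of the primary alcohol under buffered conditions should give the aldehyde without isomerising the cyclohexadiene.

Step 18
Reactants: 26 2-[(1S,6R)-6-(6-methoxy-3,5-dimethyl-4-oxo-4H-pyran-2-yl)-2,4,6-trimethylcyclohexa-2,4-dien-1-yl]acetaldehyde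
Product: 27 2-[(1S,6R)-6-(6-methoxy-3,5-dimethyl-4-oxo-4H-pyran-2-yl)-2,4,6-trimethylcyclohexa-2,4-dien-1-yl]prop-2-enal
Conditions: 37% aq. HCHO, pyrrolidine (10 mol%), propionic acid (10 mol%), iPrOH, 45 °C
Reagents that add atoms: formaldehyde, C=O
Why: Organocatalytic α-methylenation of the aldehyde (Mannich condensation with formaldehyde through the enamine, then elimination of the amine) builds the 2-substituted acrolein.

Step 19
Reactants: 27 2-[(1S,6R)-6-(6-methoxy-3,5-dimethyl-4-oxo-4H-pyran-2-yl)-2,4,6-trimethylcyclohexa-2,4-dien-1-yl]prop-2-enal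
Product: 28 2-[(1R,4R,5S,6S)-4-(6-methoxy-3,5-dimethyl-4-oxo-4H-pyran-2-yl)-2,4,6-trimethyl-7-oxabicyclo[4.1.0]hept-2-en-5-yl]prop-2-enal
Conditions: mCPBA (1.05 equiv), NaHCO3, CH2Cl2, −20 → 0 °C
Reagents that add atoms: 3-chloroperoxybenzoic acid, O=C(OO)c1cccc(Cl)c1
Why: Prilezhaev epoxidation of the electron-rich diene, in which the C4=C5 alkene is shielded on both faces by the methyl and pyrone groups of the neighbouring quaternary C6, so the peracid should attack C2=C3 from the face anti to the pseudoaxial C1 substituent and the pyrone, setting both epoxide stereocentres, while the electron-poor enal alkene is inert.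

Step 20
Reactants: 28 2-[(1R,4R,5S,6S)-4-(6-methoxy-3,5-dimethyl-4-oxo-4H-pyran-2-yl)-2,4,6-trimethyl-7-oxabicyclo[4.1.0]hept-2-en-5-yl]prop-2-enal; 29 pentan-3-one
Product: 32 (4R,5R)-5-hydroxy-6-[(1R,4R,5R,6S)-4-(6-methoxy-3,5-dimethyl-4-oxo-4H-pyran-2-yl)-2,4,6-trimethyl-7-oxabicyclo[4.1.0]hept-2-en-5-yl]-4-methylhept-6-en-3-one, via Z-enol borinate 30 (not isolated), via boron aldolate 31 (not isolated)
Conditions: (+)-Ipc2BOTf, iPr2NEt, CH2Cl2, −78 °C; then 28, −78 → −20 °C; then pH 7 buffer, MeOH, 30% H2O2, 0 °C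
Reagents that add atoms: none
Why: Diisopinocampheylboron-mediated syn-aldol, in which the Z enol borinate reacts through a chair-like six-membered transition state to give the syn relationship and the isopinocampheyl ligands direct addition to the re face of the aldehyde, so both new stereocentres are set under reagent control.

**Compound list**

1 | methyl 2-methyl-3-oxopentanoate | CCC(=O)C(C)C(=O)OC | starting material
2 | N-methoxy-N-methylacetamide | CC(=O)N(C)OC | starting material
3 | methyl 2,4-dimethyl-3,5-dioxohexanoate | COC(=O)C(C)C(=O)C(C)C(C)=O | intermediate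
4 | 4-hydroxy-3,5,6-trimethyl-2H-pyran-2-one | Cc1oc(=O)c(C)c(O)c1C | intermediate
5 | 2-methoxy-3,5,6-trimethyl-4H-pyran-4-one | COc1oc(C)c(C)c(=O)c1C | intermediate
6 | diethyl [(6-methoxy-3,5-dimethyl-4-oxo-4H-pyran-2-yl)methyl]phosphonate | CCOP(=O)(Cc1oc(OC)c(C)c(=O)c1C)OCC | intermediate
7 | prop-2-yn-1-ol | C#CCO | starting material
8 | bromomagnesium (Z)-3-(bromomagnesio)-2-methylprop-2-en-1-olate (vinylmagnesium alkoxide) | Br[Mg]OC/C(C)=C\[Mg]Br | intermediate
9 | (Z)-3-iodo-2-methylprop-2-en-1-ol | OC/C(C)=C\I | intermediate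
10 | (Z)-3-iodo-2-methylprop-2-enal | O=C/C(C)=C\I | intermediate
11 | methyl 2-[bis(2,2,2-trifluoroethoxy)phosphoryl]propanoate | COC(=O)C(C)P(=O)(OCC(F)(F)F)OCC(F)(F)F | starting material
12 | methyl (2Z,4Z)-5-iodo-2,4-dimethylpenta-2,4-dienoate | COC(=O)/C(C)=C\C(C)=C/I | intermediate
13 | (2Z,4Z)-5-iodo-2,4-dimethylpenta-2,4-dien-1-ol | OC/C(C)=C\C(C)=C/I | intermediate
14 | (2Z,4Z)-5-iodo-2,4-dimethylpenta-2,4-dienal | O=C/C(C)=C\C(C)=C/I | intermediate
15 | triethyl phosphonoacetate | CCOC(=O)CP(=O)(OCC)OCC | starting material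
16 | ethyl (2E,4Z,6Z)-7-iodo-4,6-dimethylhepta-2,4,6-trienoate | CCOC(=O)/C=C/C(C)=C\C(C)=C/I | intermediate
17 | (2E,4Z,6Z)-7-iodo-4,6-dimethylhepta-2,4,6-trien-1-ol | OC/C=C/C(C)=C\C(C)=C/I | intermediate
18 | (2E,4Z,6Z)-7-iodo-4,6-dimethylhepta-2,4,6-trien-1-yl methyl carbonate | COC(=O)OC/C=C/C(C)=C\C(C)=C/I | intermediate
19 | diethyl [(2S,3Z,5Z)-2-ethenyl-6-iodo-1-(6-methoxy-3,5-dimethyl-4-oxo-4H-pyran-2-yl)-3,5-dimethylhexa-3,5-dien-1-yl]phosphonate (both epimers at C-1) | C=C[C@H](C(c1oc(OC)c(C)c(=O)c1C)P(=O)(OCC)OCC)/C(C)=C\C(C)=C/I | intermediate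
20 | 2-[(3S,4Z,6Z)-3-ethenyl-7-iodo-4,6-dimethylhepta-1,4,6-trien-2-yl]-6-methoxy-3,5-dimethyl-4H-pyran-4-one | C=C[C@H](C(=C)c1oc(OC)c(C)c(=O)c1C)/C(C)=C\C(C)=C/I | intermediate
21 | B-alkyl-9-borabicyclo[3.3.1]nonane adduct of 20 | B1(CC[C@H](C(=C)c2oc(OC)c(C)c(=O)c2C)/C(C)=C\C(C)=C/I)C3CCCC1CCC3 | intermediate
22 | 2-[(3S,4Z,6Z)-3-(2-hydroxyethyl)-7-iodo-4,6-dimethylhepta-1,4,6-trien-2-yl]-6-methoxy-3,5-dimethyl-4H-pyran-4-one | OCC[C@H](C(=C)c1oc(OC)c(C)c(=O)c1C)/C(C)=C\C(C)=C/I | intermediate
23 | alkenylpalladium iodide formed from 22 by oxidative addition (phosphine ligands omitted) | OCC[C@H](C(=C)c1oc(OC)c(C)c(=O)c1C)/C(C)=C\C(C)=C/[Pd]I | intermediate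
24 | neopentyl-type alkylpalladium iodide formed by 6-exo carbopalladation (phosphine ligands omitted) | OCC[C@H]1C(C)=CC(C)=C[C@@]1(C[Pd]I)c1oc(OC)c(C)c(=O)c1C | intermediate
25 | 2-[(1R,6S)-6-(2-hydroxyethyl)-1,3,5-trimethylcyclohexa-2,4-dien-1-yl]-6-methoxy-3,5-dimethyl-4H-pyran-4-one | OCC[C@H]1C(C)=CC(C)=C[C@@]1(C)c1oc(OC)c(C)c(=O)c1C | intermediate
26 | 2-[(1S,6R)-6-(6-methoxy-3,5-dimethyl-4-oxo-4H-pyran-2-yl)-2,4,6-trimethylcyclohexa-2,4-dien-1-yl]acetaldehyde | O=CC[C@H]1C(C)=CC(C)=C[C@@]1(C)c1oc(OC)c(C)c(=O)c1C | intermediate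
27 | 2-[(1S,6R)-6-(6-methoxy-3,5-dimethyl-4-oxo-4H-pyran-2-yl)-2,4,6-trimethylcyclohexa-2,4-dien-1-yl]prop-2-enal | C=C(C=O)[C@H]1C(C)=CC(C)=C[C@@]1(C)c1oc(OC)c(C)c(=O)c1C | intermediate
28 | 2-[(1R,4R,5S,6S)-4-(6-methoxy-3,5-dimethyl-4-oxo-4H-pyran-2-yl)-2,4,6-trimethyl-7-oxabicyclo[4.1.0]hept-2-en-5-yl]prop-2-enal | C=C(C=O)[C@H]1[C@]2(C)O[C@@H]2C(C)=C[C@@]1(C)c1oc(OC)c(C)c(=O)c1C | intermediate
29 | pentan-3-one | CCC(=O)CC | starting material
30 | (Z)-pent-2-en-3-yl diisopinocampheylborinate (isopinocampheyl groups from (−)-α-pinene) | C/C=C(/CC)OB([C@H]1C[C@H]2C[C@@H]([C@@H]1C)C2(C)C)[C@H]1C[C@H]2C[C@@H]([C@@H]1C)C2(C)C | intermediate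
31 | O-diisopinocampheylboryl aldolate of 32 | C=C([C@H](OB([C@H]1C[C@H]2C[C@@H]([C@@H]1C)C2(C)C)[C@H]1C[C@H]2C[C@@H]([C@@H]1C)C2(C)C)[C@@H](C)C(=O)CC)[C@H]1[C@]2(C)O[C@@H]2C(C)=C[C@@]1(C)c1oc(OC)c(C)c(=O)c1C | intermediate
32 | (4R,5R)-5-hydroxy-6-[(1R,4R,5R,6S)-4-(6-methoxy-3,5-dimethyl-4-oxo-4H-pyran-2-yl)-2,4,6-trimethyl-7-oxabicyclo[4.1.0]hept-2-en-5-yl]-4-methylhept-6-en-3-one | C=C([C@H](O)[C@@H](C)C(=O)CC)[C@H]1[C@]2(C)O[C@@H]2C(C)=C[C@@]1(C)c1oc(OC)c(C)c(=O)c1C | target

**Totals.** Total step count: 20. Longest linear sequence: 16 steps (steps 5 to 20, from prop-2-yn-1-ol); the pyrone branch (steps 1 to 4) joins at step 13.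

**Steps most likely to fail and their fallbacks**

Step 16 (key cyclisation). The carbopalladation may show poor facial selectivity at C6, or the alkylpalladium species may be diverted by 3-exo attack on the neighbouring alkene or by reduction of the alkenylpalladium species before ring closure. The fallback changes the polarity of the ring closure. Setting out from 22, conjugate reduction of the pyrone-activated methylene with [(Ph3P)CuH]6 (toluene, rt, aqueous work-up) should give 2-[(2RS,3R,4Z,6Z)-3-(2-hydroxyethyl)-7-iodo-4,6-dimethylhepta-4,6-dien-2-yl]-6-methoxy-3,5-dimethyl-4H-pyran-4-one F1. Its pyrone-stabilised carbanion (KOtBu, THF) would then be coupled with the alkenyl iodide under Pd(PPh3)4 catalysis (intramolecular enolate alkenylation), which forms the same C5–C6 bond and comes back to the route at 25.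

Step 13 (allylic alkylation). The carbanion may attack the remote positions of the trienyl system or the unsubstituted allyl terminus, the Z alkenes may be scrambled through allyl isomerisation, or the enantioselectivity may be low. The fallback is a conjugate-addition entry. Setting out from 17, MnO2 oxidation should give (2E,4Z,6Z)-7-iodo-4,6-dimethylhepta-2,4,6-trienal F2. Iminium-catalysed Michael addition of 6 (diarylprolinol trimethylsilyl ether, benzoic acid, toluene) should give diethyl [(2S,3Z,5Z)-6-iodo-1-(6-methoxy-3,5-dimethyl-4-oxo-4H-pyran-2-yl)-3,5-dimethyl-2-(2-oxoethyl)hexa-3,5-dien-1-yl]phosphonate F3. NaBH4 reduction gives diethyl [(2S,3Z,5Z)-2-(2-hydroxyethyl)-6-iodo-1-(6-methoxy-3,5-dimethyl-4-oxo-4H-pyran-2-yl)-3,5-dimethylhexa-3,5-dien-1-yl]phosphonate F4. Methylenation of F4 with NaH and paraformaldehyde comes back to the route at 22.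

Step 19 (epoxidation). The peracid may discriminate poorly between the C2=C3 and C4=C5 alkenes, attack the hindered face, or open the vinyl epoxide through the acid formed. The fallback moves from substrate control to catalyst control: asymmetric dioxirane epoxidation of 27 with the fructose-derived chiral ketone whose sense matches attack anti to the side chain (KHSO5, K2CO3 buffer, MeCN–dimethoxymethane–water, 0 °C). This method responds strongly to alkene substitution and runs at basic pH; it sets out from 27 and comes back at 28 without a new compound.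

Further compounds
F1 | step 16 | 2-[(2RS,3R,4Z,6Z)-3-(2-hydroxyethyl)-7-iodo-4,6-dimethylhepta-4,6-dien-2-yl]-6-methoxy-3,5-dimethyl-4H-pyran-4-one | OCC[C@H](C(C)c1oc(OC)c(C)c(=O)c1C)/C(C)=C\C(C)=C/I
F2 | step 13 | (2E,4Z,6Z)-7-iodo-4,6-dimethylhepta-2,4,6-trienal | O=C/C=C/C(C)=C\C(C)=C/I
F3 | step 13 | diethyl [(2S,3Z,5Z)-6-iodo-1-(6-methoxy-3,5-dimethyl-4-oxo-4H-pyran-2-yl)-3,5-dimethyl-2-(2-oxoethyl)hexa-3,5-dien-1-yl]phosphonate | O=CC[C@H](C(c1oc(OC)c(C)c(=O)c1C)P(=O)(OCC)OCC)/C(C)=C\C(C)=C/I
F4 | step 13 | diethyl [(2S,3Z,5Z)-2-(2-hydroxyethyl)-6-iodo-1-(6-methoxy-3,5-dimethyl-4-oxo-4H-pyran-2-yl)-3,5-dimethylhexa-3,5-dien-1-yl]phosphonate | OCC[C@H](C(c1oc(OC)c(C)c(=O)c1C)P(=O)(OCC)OCC)/C(C)=C\C(C)=C/I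
F0 | step 19 | none | none
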